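**Plan**
Ring A is the aromatic ring and ring B the pyran ring of the chromene (atoms O1, C2 … C8a); ring C is the acylated cyclohexadienone.
Retrosynthesis: first the C8–CH2 bond of the methylene bridge is cut; then, after benzenesulfinic acid is added back across C3=C4, the C4–C4a and C2–C3 bonds of ring B are cut together; then O1–C2; in ring C the bond from the quaternary carbon to the prenyl group.
Forward: phloroglucinol is acylated and its para oxygen is alkylated with a 2-carboxyprop-2-yl group; a decarboxylative radical (4+2) annulation with phenyl vinyl sulfone (an acetylene equivalent) closes ring B; loss of sulfinate gives the chromene; a Mannich base at C8 then joins it to ring C.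
Enabling feature: C2 is a tertiary carbon on the aryl ether oxygen O1, so its carboxylic acid gives a stabilised, nucleophilic radical on decarboxylation; the two ring A carbons ortho to O1 are equivalent by symmetry and activated by three oxygens, so one becomes C4a without a regiochemical question and the other stays free as C8 for the bridge.
Stereochemistry: the single (R) quaternary centre of ring C is set by a palladium-catalysed asymmetric allylic dearomatisation (Tsuji–Trost) of a C-methyl acylphloroglucinol; it bears no hydrogen and is not touched afterwards.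

Key step: step 5

Assumption: the sense of induction in step 9 cannot be predicted with confidence, so the (S,S) ligand is written and the (R,R) ligand is used instead if a test run gives the (S) centre; ring C compounds are drawn as one of several enol tautomers.

**Step 1**
Reactants: 1 phloroglucinol; 2 isobutyryl chloride
Product: 3 2-methyl-1-(2,4,6-trihydroxyphenyl)propan-1-one
Conditions: AlCl3 (3.5 equiv), PhNO2, 65 °C; then ice, aq. HCl
Reagents that add atoms: none
Why: Friedel–Crafts C-acylation of the very electron-rich ring, in which all three ring carbons are equivalent and the first acyl group slows a second acylation.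

**Step 2**
Reactants: 3 2-methyl-1-(2,4,6-trihydroxyphenyl)propan-1-one; 4 ethyl 2-bromo-2-methylpropanoate
Product: 5 ethyl 2-[3,5-dihydroxy-4-(2-methylpropanoyl)phenoxy]-2-methylpropanoate
Conditions: K2CO3 (1.2 equiv), DMF, 60 °C
Reagents that add atoms: none
Why: Williamson-type O-alkylation that should take place at the para hydroxyl, the most acidic one and the only one not hydrogen-bonded to the ketone, while the tertiary electrophile disfavours C-alkylation of the ring.

**Step 3**
Reactants: 5 ethyl 2-[3,5-dihydroxy-4-(2-methylpropanoyl)phenoxy]-2-methylpropanoate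
Product: 6 2-[3,5-dihydroxy-4-(2-methylpropanoyl)phenoxy]-2-methylpropanoic acid
Conditions: LiOH·H2O (4 equiv), THF/MeOH/H2O, 50 °C, degassed; then 1 M HCl
Reagents that add atoms: lithium hydroxide, [Li+].[OH-]
Why: Saponification of the ester; the aryl ketone and the tertiary aryl ether are inert to hydroxide under these conditions.

**Step 4**
Reactants: 6 2-[3,5-dihydroxy-4-(2-methylpropanoyl)phenoxy]-2-methylpropanoic acid
Product: 7 1,3-dioxoisoindolin-2-yl 2-[3,5-dihydroxy-4-(2-methylpropanoyl)phenoxy]-2-methylpropanoate
Conditions: N-hydroxyphthalimide (1.1 equiv), N,N'-diisopropylcarbodiimide (1.1 equiv), DMAP (2 mol %), CH2Cl2, 0 → 25 °C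
Reagents that add atoms: N-hydroxyphthalimide, ON1C(=O)c2ccccc2C1=O
Why: Carbodiimide esterification with the acidic N-hydroxy imide; the two chelated phenols are poor nucleophiles and, being meta to the ether oxygen, cannot lactonise onto the activated acid.

**Step 5**
Reactants: 7 1,3-dioxoisoindolin-2-yl 2-[3,5-dihydroxy-4-(2-methylpropanoyl)phenoxy]-2-methylpropanoate; 8 phenyl vinyl sulfone
Product: 9 racemic 1-[5,7-dihydroxy-2,2-dimethyl-4-(phenylsulfonyl)-3,4-dihydro-2H-chromen-6-yl]-2-methylpropan-1-one
Conditions: 8 (3 equiv), fac-Ir(ppy)3 (1 mol %), degassed MeCN, blue LEDs (450 nm), 25 °C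
Reagents that add atoms: none
Why: Proposed new method: single-electron reduction of the N-acyloxyphthalimide 7 by photoexcited fac-Ir(ppy)3 releases CO2 and the tertiary, oxygen-stabilised, nucleophilic radical at C2, which adds to the unsubstituted terminus of the electron-poor alkene 8 (Giese addition, C2–C3 bond) to give an electrophilic alpha-sulfonyl radical at C4. This radical closes ring B by homolytic aromatic substitution at the ortho ring carbon C4a (six-membered closure, 6-exo with respect to the C4a=C5 ring bond, helped by the gem-dimethyl group and by polarity matching with the trioxygenated ring A); the cyclohexadienyl radical is then oxidised by the tetravalent iridium species and the phthalimide anion takes up the proton, so the cycle is redox neutral. The closest known reaction type is the photoredox decarboxylative radical addition and aryl cyclisation cascade of N-acyloxyphthalimides (oxindoles from N-arylacrylamides), together with radical (4+2) annulations of heteroatom-substituted alkyl radicals with electron-poor alkenes that give tetrahydroquinolines and chromans. The stereocentre formed at C4 arises as the racemate and needs no control, because step 6 removes it. The step needs addition of the C2 radical to 8 to outrun hydrogen abstraction, and ring closure to outrun oligomerisation of 8 or ipso attack; the polarity mismatch between the alpha-sulfonyl radical and a second molecule of 8 and the absence of a hydrogen donor should secure this. No regiochemical question arises, because the two ring carbons ortho to the ether oxygen of 7 are equivalent by symmetry and the one left untouched becomes C8.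

**Step 6**
Reactants: 9 racemic 1-[5,7-dihydroxy-2,2-dimethyl-4-(phenylsulfonyl)-3,4-dihydro-2H-chromen-6-yl]-2-methylpropan-1-one
Product: 10 1-(5,7-dihydroxy-2,2-dimethyl-2H-chromen-6-yl)-2-methylpropan-1-one
Conditions: DBU (3 equiv), MeCN, 25 → 50 °C; then aq. NH4Cl
Reagents that add atoms: none
Why: Base-induced elimination of benzenesulfinate from the benzylic C4, assisted by the phenoxide para to C4a, followed by proton loss from C3, which should give the conjugated C3=C4 double bond of the chromene.

**Step 7**
Reactants: 10 1-(5,7-dihydroxy-2,2-dimethyl-2H-chromen-6-yl)-2-methylpropan-1-one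
Product: 11 1-[8-[(dimethylamino)methyl]-5,7-dihydroxy-2,2-dimethyl-2H-chromen-6-yl]-2-methylpropan-1-one
Conditions: aq. CH2O (37 %, 1.1 equiv), Me2NH (40 % aq., 1.5 equiv), EtOH, 0 → 25 °C
Reagents that add atoms: formaldehyde, C=O; dimethylamine, CNC
Why: Mannich aminomethylation at C8, the only free and strongly activated position of ring A, with excess amine holding the one-carbon unit as the Mannich base and not as a symmetrical dimer.

**Step 8**
Reactants: 12 2-methylphloroglucinol (2,4,6-trihydroxytoluene); 2 isobutyryl chloride
Product: 13 2-methyl-1-(2,4,6-trihydroxy-3-methylphenyl)propan-1-one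
Conditions: AlCl3 (3.5 equiv), PhNO2, 65 °C; then ice, aq. HCl
Reagents that add atoms: none
Why: Friedel–Crafts C-acylation; the two free ring carbons of 12 are equivalent, so one ketone should result.

**Step 9**
Reactants: 13 2-methyl-1-(2,4,6-trihydroxy-3-methylphenyl)propan-1-one; 14 3-methylbut-2-en-1-yl acetate (prenyl acetate)
Product: 15 (4R)-3,5-dihydroxy-4-methyl-4-(3-methylbut-2-en-1-yl)-2-(2-methylpropanoyl)cyclohexa-2,5-dien-1-one
Conditions: 14 (1.0 equiv), Pd2(dba)3·CHCl3 (2.5 mol %), (S,S)-DACH-phenyl ligand [N,N'-((1S,2S)-cyclohexane-1,2-diyl)bis(2-(diphenylphosphino)benzamide)] (7.5 mol %), Et3N (1.2 equiv), CH2Cl2, 0 → 25 °C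
Reagents that add atoms: none
Why: Tsuji–Trost asymmetric allylic alkylation run as a dearomatisation, in which the phenoxide of 13 attacks the CH2 terminus of the 1,1-dimethylallyl complex formed from zerovalent palladium through its methyl-bearing ring carbon, and the chiral diphosphine pocket distinguishes the two enantiotopic faces of the flat nucleophile to set the quaternary (R) centre.

**Step 10**
Reactants: 11 1-[8-[(dimethylamino)methyl]-5,7-dihydroxy-2,2-dimethyl-2H-chromen-6-yl]-2-methylpropan-1-one; 15 (4R)-3,5-dihydroxy-4-methyl-4-(3-methylbut-2-en-1-yl)-2-(2-methylpropanoyl)cyclohexa-2,5-dien-1-one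
Product: 16 (4R)-6-{[5,7-dihydroxy-2,2-dimethyl-6-(2-methylpropanoyl)-2H-chromen-8-yl]methyl}-3,5-dihydroxy-4-methyl-4-(3-methylbut-2-en-1-yl)-2-(2-methylpropanoyl)cyclohexa-2,5-dien-1-one (CNP0319758.1)
Conditions: 15 (1.2 equiv), MeCN, 60 °C, N2, dark
Reagents that add atoms: none
Why: The acidic ring C enol protonates the Mannich base, dimethylamine is lost to give the ortho-quinone methide of ring A, and Michael addition of the free enolic ring carbon of 15 should form the methylene bridge without touching the quaternary centre.

**Compound list**
1 | phloroglucinol | Oc1cc(O)cc(O)c1 | starting material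
2 | isobutyryl chloride | CC(C)C(Cl)=O | starting material
3 | 2-methyl-1-(2,4,6-trihydroxyphenyl)propan-1-one | CC(C)C(=O)c1c(O)cc(O)cc1O | intermediate
4 | ethyl 2-bromo-2-methylpropanoate | CCOC(=O)C(C)(C)Br | starting material
5 | ethyl 2-[3,5-dihydroxy-4-(2-methylpropanoyl)phenoxy]-2-methylpropanoate | CCOC(=O)C(C)(C)Oc1cc(O)c(C(=O)C(C)C)c(O)c1 | intermediate
6 | 2-[3,5-dihydroxy-4-(2-methylpropanoyl)phenoxy]-2-methylpropanoic acid | CC(C)C(=O)c1c(O)cc(OC(C)(C)C(=O)O)cc1O | intermediate
7 | 1,3-dioxoisoindolin-2-yl 2-[3,5-dihydroxy-4-(2-methylpropanoyl)phenoxy]-2-methylpropanoate | CC(C)C(=O)c1c(O)cc(OC(C)(C)C(=O)ON2C(=O)c3ccccc3C2=O)cc1O | intermediate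
8 | phenyl vinyl sulfone | C=CS(=O)(=O)c1ccccc1 | starting material
9 | racemic 1-[5,7-dihydroxy-2,2-dimethyl-4-(phenylsulfonyl)-3,4-dihydro-2H-chromen-6-yl]-2-methylpropan-1-one | CC(C)C(=O)c1c(O)cc2OC(C)(C)CC(S(=O)(=O)c3ccccc3)c2c1O | intermediate
10 | 1-(5,7-dihydroxy-2,2-dimethyl-2H-chromen-6-yl)-2-methylpropan-1-one | CC(C)C(=O)c1c(O)cc2OC(C)(C)C=Cc2c1O | intermediate
11 | 1-[8-[(dimethylamino)methyl]-5,7-dihydroxy-2,2-dimethyl-2H-chromen-6-yl]-2-methylpropan-1-one | CC(C)C(=O)c1c(O)c(CN(C)C)c2OC(C)(C)C=Cc2c1O | intermediate
12 | 2-methylphloroglucinol (2,4,6-trihydroxytoluene) | Cc1c(O)cc(O)cc1O | starting material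
13 | 2-methyl-1-(2,4,6-trihydroxy-3-methylphenyl)propan-1-one | CC(C)C(=O)c1c(O)cc(O)c(C)c1O | intermediate
14 | 3-methylbut-2-en-1-yl acetate (prenyl acetate) | CC(C)=CCOC(C)=O | starting material
15 | (4R)-3,5-dihydroxy-4-methyl-4-(3-methylbut-2-en-1-yl)-2-(2-methylpropanoyl)cyclohexa-2,5-dien-1-one | CC(C)=CC[C@]1(C)C(O)=CC(=O)C(C(=O)C(C)C)=C1O | intermediate
16 | (4R)-6-{[5,7-dihydroxy-2,2-dimethyl-6-(2-methylpropanoyl)-2H-chromen-8-yl]methyl}-3,5-dihydroxy-4-methyl-4-(3-methylbut-2-en-1-yl)-2-(2-methylpropanoyl)cyclohexa-2,5-dien-1-one | CC(C)=CC[C@]1(C)C(O)=C(Cc2c(O)c(C(=O)C(C)C)c(O)c3c2OC(C)(C)C=C3)C(=O)C(C(=O)C(C)C)=C1O | target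

**Count and risks**
Total steps: 10. Longest linear sequence: 8 steps (steps 1 to 7, then step 10).

Steps most likely to fail:

1. Step 5. The adduct radical may be reduced or may add to further alkene before it closes on the ring, it may attack the ipso carbon with aryl migration, or the free phenols may quench the excited photocatalyst. Fallback (known chemistry): the route sets out again from 3. O-alkylation of the para hydroxyl with 3-chloro-3-methylbut-1-yne (K2CO3, KI, CuI cat., acetone, reflux) should give 1-[2,6-dihydroxy-4-(2-methylbut-3-yn-2-yloxy)phenyl]-2-methylpropan-1-one F1. Heating F1 in N,N-diethylaniline at about 150 °C should bring about aromatic Claisen rearrangement to the ortho allenyl phenol, 1,5-hydrogen shift and oxa-6π electrocyclisation. Because both ortho carbons are equivalent, only chromene 10 should form, and the route is rejoined at 10.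

2. Step 9. Facial selectivity may be poor, allylation may compete at the unsubstituted ring carbon or at oxygen, and reversible ionisation of the new C–prenyl bond by palladium may erode the enantiomeric purity. Fallback: the route sets out from 13. Dearomative C-prenylation without asymmetric control (NaOMe, MeOH, prenyl bromide, 0 °C) should give racemic 3,5-dihydroxy-4-methyl-4-(3-methylbut-2-en-1-yl)-2-(2-methylpropanoyl)cyclohexa-2,5-dien-1-one F2. This vinylogous acid is then resolved by fractional crystallisation of its salt with enantiopure 1-phenylethylamine, aiming at the 1-phenylethylammonium salt of the (R) acid F3; the amine enantiomer that crystallises with the (R) acid is chosen by trial. Acidification of F3 (1 M HCl, EtOAc) returns the route to 15.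

3. Step 10. Retro-Mannich scrambling of the one-carbon unit may give symmetrical dimers, and the quinone methide may be captured by the prenyl double bond or at an enol oxygen. Fallback: the roles of the partners are reversed, setting out from 15. Aminomethylation of its free ring carbon (aq. CH2O, Me2NH, EtOH, 0 °C) should give (4R)-6-[(dimethylamino)methyl]-3,5-dihydroxy-4-methyl-4-(3-methylbut-2-en-1-yl)-2-(2-methylpropanoyl)cyclohexa-2,5-dien-1-one F4. Warming F4 with chromene 10 in MeCN should release the exocyclic methylene trione of ring C, which the free C8 of 10 captures in a Friedel–Crafts-type Michael addition; the route is rejoined at 16.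

**Further compounds**
F1 | step 5 | 1-[2,6-dihydroxy-4-(2-methylbut-3-yn-2-yloxy)phenyl]-2-methylpropan-1-one | CC(C)C(=O)c1c(O)cc(OC(C)(C)C#C)cc1O
F2 | step 9 | racemic 3,5-dihydroxy-4-methyl-4-(3-methylbut-2-en-1-yl)-2-(2-methylpropanoyl)cyclohexa-2,5-dien-1-one | CC(C)=CCC1(C)C(O)=CC(=O)C(C(=O)C(C)C)=C1O
F3 | step 9 | 1-phenylethylammonium salt of (4R)-3,5-dihydroxy-4-methyl-4-(3-methylbut-2-en-1-yl)-2-(2-methylpropanoyl)cyclohexa-2,5-dien-1-one (written as acid and amine; the SMILES omits the configuration of the amine) | CC(C)=CC[C@]1(C)C(O)=CC(=O)C(C(=O)C(C)C)=C1O.CC(N)c1ccccc1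
F4 | step 10 | (4R)-6-[(dimethylamino)methyl]-3,5-dihydroxy-4-methyl-4-(3-methylbut-2-en-1-yl)-2-(2-methylpropanoyl)cyclohexa-2,5-dien-1-one | CC(C)=CC[C@]1(C)C(O)=C(CN(C)C)C(=O)C(C(=O)C(C)C)=C1O
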